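5 questions stand on this flask, and they turn on one balance of the solid substrate, the one thing charged.

| flask | solid substrate | remark | time |
|---|---|---|---|
| elm | 0.021 M | run made earlier |  |
| maple | 0.031 M | run made earlier |  |
| flask | 0.041 M |  | 10 d |

| run | time / d | solid substrate / % | target / % | isomer of the product / % |
|---|---|---|---|---|
| elm | 1.67 | 0.1 | 42.4 | 32.7 |
| elm | 3.00 | 0 | 42.5 | 32.7 |
| elm | 5.00 | 0 | 41.8 | 32.7 |
| elm | 6.00 | 0 | 42.3 | 33.0 |
| elm | 8.00 | 0 | 42.6 | 32.9 |
| maple | 0.625 | 10.1 | 34.2 | 24.8 |
| maple | 2.08 | 0 | 42.0 | 32.4 |
| maple | 4.00 | 0.4 | 42.5 | 32.7 |
| maple | 6.00 | 0 | 42.5 | 33.1 |
| maple | 8.00 | 0 | 42.6 | 32.7 |

(each reading ± 0.3 percentage points)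

- solid, in amounts per volume of the solution: solid substrate
- at the start none of the solid substrate is in solution
- what has only dissolved of solid substrate counts as not reacted
- what has gone from starting material into another species counts as reacted, even if it can come back
- the reaction counts as stopped when no species that holds the solid substrate changes by six tenths of a point or more over the second half of the time
- starting material means what is dissolved; the solid is not counted in it

- the state of affairs at 10 d: stopped, and by what, or still going (for what has run out or reacted, a solid counts together with what of it has only dissolved) (it is still moving / all of the solid substrate has reacted / forward and back rates have come level)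
- part of the solid substrate that has turned into other species by 10 d (what has only dissolved does not count)
- the target standing at 10 d, as a percentage of the solid substrate charged
- the isomer of the product standing at 10 d, as a percentage of the solid substrate charged
- the starting material standing at 10 d, as a percentage of the solid substrate charged

At the last reading, elm has 24.5% of its charge outside solid, target and isomer, and maple has 24.7%. That is a difference of 0.2 percentage points against a scatter of 0.3 points. Their mean, 24.6%, is the missing share, the remainder of the mass balance; times the charge it gives c(missing).

Two chemists read this differently. The first looks at maple at 0.625 d, where solid still stands at 10.1%. The missing share there is 30.9%, so c(missing) is 0.00958 M, which he takes as dissolved starting material and as the solubility, or a lower limit on it. The runs' share on the flask's charge gives 0.0101 M and his own figure is 0.0102 M; both stand above that, hence his words “so some solid should survive”. His forecast: forward and back rates have come level, conversion 70.9%, target 40%, isomer 30.9%, starting material 23.4%.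

The second holds the share fixed. In the runs c(missing) ends at 0.00514 M in elm and 0.00766 M in maple, higher with the higher charge, and the maple figure of 0.00958 M was read while solid was still going. To her it shows what can dissolve, not a limit. She expects no solid in the flask, target 42.6%, isomer 32.8%, and the missing share 24.6%, in what the readings do not list.

In the flask forward and back rates have come level: conversion 88.2%, target 42.5%, isomer 32.8%, starting material 11.8%.

    starting material ⇌ target (K = 3.60, k = 0.00399 min⁻¹)
    starting material ⇌ isomer of the product (K = 2.78, k = 0.00183 min⁻¹)
    target ⇌ isomer of the product (k = 0.00412 min⁻¹)
    starting material ⇌ dormant form (K = 1.10, k = 9.34 × 10⁻⁴ min⁻¹)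
    solid substrate ⇌ starting material, rate k5*(cs5 - [starting material]) while solid is left; crystals form when [starting material] > cs5 (solubility = 26.0 mM, k = 0.00147 min⁻¹)

Solid stands at 0% at 10.0 d, and the flask holds dormant form at 13.0% beside its starting material. Its missing share is 24.7%, against 24.6% from the runs. The solubility in the scheme is 26 mM; at this flask's share of starting material, c(starting material) comes to that at a charge of 0.220 M, and the first chemist's surviving solid belongs above that charge. In the neighbour flask with 0.10 M, the missing share gives c(missing) of 0.0246 M, above the maple figure of 0.00958 M, and its solid stands at 0%.

All runs stem from a simulated flask with made-up constants; noise was put on by code.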